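**Direct plan and its weak points**

A direct plan would take formononetin A1, acylate its 7-OH, reduce the isoflavone by transfer hydrogenation with dynamic kinetic resolution to the cis-isoflavan-4-ol pivalate A2, close the dihydrofuran of medicarpin pivalate A3 by a hydroxyl-directed palladium-catalysed C–H oxygenation, hydrogenolyse most of A3 to vestitol pivalate A4, and join A3 with A4 by acid-catalysed Friedel–Crafts alkylation before deacylation.
Its weakest step would be the oxidative C–H/C–O closure of the dihydrofuran: such closures are known only for tertiary homobenzylic alcohols, and a secondary benzylic alcohol would rather be oxidised to the ketone or ionised, so this ring closure would be left to chance.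
The dihydrofuran would also be made only to be unmade: because ring B of A1 carries no 2'-oxygen, the ring would be closed to bring an oxygen onto ring B, then opened by hydrogenolysis in one partner and by acid in the other, so the middle of the plan would add no lasting complexity.
The acid-mediated union would be the step least welcome on late material: it would use three equivalents of A3-derived material per product, leave the C4 configuration to the neighbouring aryl group alone, and let a benzylic cation meet electron-rich arenes (elimination to the isoflavene, wrong-site or repeated alkylation) with no means of correcting C4 afterwards.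

**Plan of the new route**

Hardest feature: C4 of the upper unit (chroman rings A/C, aryl ring B) is a methine between ring A, ring B' and C3 that must be trans to C3, while the remote C3' of the lower unit (chroman rings A'/C', aryl ring B') needs the same handedness.
Retrosynthesis: C2 and C2' are raised to acetals; both pyran rings are then cut by the same retro-oxa-Diels–Alder (O1–C2 and C3–C4; O1'–C2' and C3'–C4'), and the C4–ring B' bond is cut as an aryl-metal addition to an aldehyde.
Order of rings: the four benzene rings are bought; pyran ring C' is made first (C3' set), then the C4–ring B' bond, and pyran ring C last, around the already joined diarylmethylidene, with C3 and C4 set together.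
Enabling feature: in each unit O1 sits on C8a, ortho to C4a which carries C4, so O1–C8a–C4a–C4 is a latent ortho-quinone methide and C2–C3 with its aryl ring the enol-ether partner; C4 lies between ring A and ring B' and is therefore the methide carbon that an aldehyde and an aryl metal supply.
One aldehyde (ring A = ring A') feeds both quinone methides, and one enantiomer of a recoverable alcohol on both enol ethers fixes C3', C3 and C4 by reagent control.
No dihydrofuran is made and unmade, no C–H oxidation is needed because every ring oxygen is bought in place, no benzylic cation meets a free polyphenol, and the last step on precious material is a hydrogenolysis.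

Key step: step 10

Assumption: the (E)-enol ethers of trans-2-phenylcyclohexanol are taken to react in the s-trans conformation on the face away from the phenyl ring, which makes the (1S,2R) alcohol the one that leads to the (3S) series; if the sense proved opposite, the (1R,2S) alcohol would be used and nothing else would change.

**Route**

Step 1
Reactants: 1 4-(benzyloxy)-2-hydroxybenzaldehyde
Product: 2 5-(benzyloxy)-2-formylphenyl tert-butyl carbonate
Conditions: Boc2O (1.1 equiv), iPr2NEt (1.2 equiv), DMAP (5 mol %), THF, 0 °C to rt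
Reagents that add atoms: di-tert-butyl dicarbonate, CC(C)(C)OC(=O)OC(=O)OC(C)(C)C
Why: DMAP-catalysed O-acylation of the phenol gives the aryl tert-butyl carbonate that later serves as the trigger for quinone methide formation, and the aldehyde is not affected.

Step 2
Reactants: 2 5-(benzyloxy)-2-formylphenyl tert-butyl carbonate
Product: 3 5-(benzyloxy)-2-(hydroxymethyl)phenyl tert-butyl carbonate
Conditions: BH3·THF (1.0 equiv), THF, 0 °C; MeOH quench, aqueous work-up
Reagents that add atoms: none
Why: Borane reduction of the aldehyde passes through a neutral borate ester that does not attack the neighbouring carbonate, so the Boc group should stay on the phenol until a magnesium alkoxide is made on purpose.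

Step 3
Reactants: 4 5-bromo-2-hydroxy-4-methoxybenzaldehyde
Product: 5 2-(benzyloxy)-5-bromo-4-methoxybenzaldehyde
Conditions: BnBr (1.1 equiv), K2CO3 (1.5 equiv), DMF, rt
Reagents that add atoms: benzyl bromide, BrCc1ccccc1
Why: Williamson etherification of the phenol installs a benzyl group that survives tert-butyllithium and silyl triflate and leaves with the other benzyl groups in the last step.

Step 4
Reactants: 5 2-(benzyloxy)-5-bromo-4-methoxybenzaldehyde
Product: 6 1-(benzyloxy)-4-bromo-2-[(E)-2-iodoethenyl]-5-methoxybenzene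
Conditions: CHI3 (2 equiv), CrCl2 (6 equiv), THF, 0 °C to rt
Reagents that add atoms: iodoform, IC(I)I
Why: Takai olefination, in which the geminal dichromium reagent from CHI3 and CrCl2 adds to the aldehyde and eliminates to the (E)-vinyl iodide, while the aryl bromide is inert to CrCl2 without a nickel co-catalyst.

Step 5
Reactants: 6 1-(benzyloxy)-4-bromo-2-[(E)-2-iodoethenyl]-5-methoxybenzene; 7 (1S,2R)-2-phenylcyclohexan-1-ol (trans)
Product: 8 1-(benzyloxy)-4-bromo-5-methoxy-2-[(E)-2-{[(1S,2R)-2-phenylcyclohexyl]oxy}ethenyl]benzene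
Conditions: CuI (10 mol %), 3,4,7,8-tetramethyl-1,10-phenanthroline (20 mol %), Cs2CO3 (1.5 equiv), toluene, 80 °C
Reagents that add atoms: none
Why: Ullmann-type copper-catalysed O-vinylation of a secondary alcohol proceeds with retention of alkene geometry, the vinyl iodide reacting much faster than the electron-rich aryl bromide and the stereocentres of 7 staying untouched.

Step 6
Reactants: 3 5-(benzyloxy)-2-(hydroxymethyl)phenyl tert-butyl carbonate; 8 1-(benzyloxy)-4-bromo-5-methoxy-2-[(E)-2-{[(1S,2R)-2-phenylcyclohexyl]oxy}ethenyl]benzene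
Product: 11 (2R,3S)-7-(benzyloxy)-3-[2-(benzyloxy)-5-bromo-4-methoxyphenyl]-2-{[(1S,2R)-2-phenylcyclohexyl]oxy}chromane, via chloromagnesium alkoxide 9 (not isolated), via ortho-quinone methide 10 (not isolated)
Conditions: 3 (1.5 equiv), 8 (1.0 equiv), t-BuMgCl (1.5 equiv), toluene, −78 °C to rt
Reagents that add atoms: none
Why: Inverse-electron-demand oxa-Diels–Alder reaction of an ortho-quinone methide, in which alkoxide 9 takes over the Boc group and expels tert-butyl carbonate to give 10, whose methylene carbon bonds to the aryl-bearing carbon of 8 while its oxygen closes on the oxocarbenium carbon; suprafacial addition to the (E)-enol ether makes C2' and C3' trans, and the phenyl group of the auxiliary screens one face so that C3' should arise (S).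

Step 7
Reactants: 12 2-hydroxy-4-methoxybenzaldehyde
Product: 13 2-(benzyloxy)-4-methoxybenzaldehyde
Conditions: BnBr (1.1 equiv), K2CO3 (1.5 equiv), DMF, rt
Reagents that add atoms: benzyl bromide, BrCc1ccccc1
Why: Williamson etherification of the phenol, as for ring B', gives the benzyl ether that is carried to the last step.

Step 8
Reactants: 13 2-(benzyloxy)-4-methoxybenzaldehyde
Product: 14 2-(benzyloxy)-1-[(E)-2-iodoethenyl]-4-methoxybenzene
Conditions: CHI3 (2 equiv), CrCl2 (6 equiv), THF, 0 °C to rt
Reagents that add atoms: iodoform, IC(I)I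
Why: Takai olefination of the aryl aldehyde gives the (E)-vinyl iodide by addition of the geminal dichromium reagent and elimination.

Step 9
Reactants: 14 2-(benzyloxy)-1-[(E)-2-iodoethenyl]-4-methoxybenzene; 7 (1S,2R)-2-phenylcyclohexan-1-ol (trans)
Product: 15 2-(benzyloxy)-4-methoxy-1-[(E)-2-{[(1S,2R)-2-phenylcyclohexyl]oxy}ethenyl]benzene
Conditions: CuI (10 mol %), 3,4,7,8-tetramethyl-1,10-phenanthroline (20 mol %), Cs2CO3 (1.5 equiv), toluene, 80 °C
Reagents that add atoms: none
Why: Ullmann-type copper-catalysed O-vinylation with retention of the (E) geometry gives the second enol ether carrying the same enantiomer of the auxiliary.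

Step 10
Reactants: 11 (2R,3S)-7-(benzyloxy)-3-[2-(benzyloxy)-5-bromo-4-methoxyphenyl]-2-{[(1S,2R)-2-phenylcyclohexyl]oxy}chromane; 2 5-(benzyloxy)-2-formylphenyl tert-butyl carbonate; 15 2-(benzyloxy)-4-methoxy-1-[(E)-2-{[(1S,2R)-2-phenylcyclohexyl]oxy}ethenyl]benzene
Product: 20 (2R,3S,4R)-7-(benzyloxy)-3-[2-(benzyloxy)-4-methoxyphenyl]-4-{4-(benzyloxy)-5-[(2R,3S)-7-(benzyloxy)-2-{[(1S,2R)-2-phenylcyclohexyl]oxy}chroman-3-yl]-2-methoxyphenyl}-2-{[(1S,2R)-2-phenylcyclohexyl]oxy}chromane, via aryllithium 16 (not isolated), via arylmagnesium bromide 17 (not isolated), via bromomagnesium diarylmethoxide 18 (not isolated), via ortho-quinone methide 19 (not isolated)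
Conditions: 11, t-BuLi (2.0 equiv), Et2O, −78 °C; MgBr2·OEt2 (1.1 equiv), −78 to −40 °C; add to 2 (1.1 equiv) and 15 (2.5 equiv), toluene, −78 °C to rt; NaHCO3 work-up
Reagents that add atoms: none
Why: Bromine–lithium exchange and transmetalation give 17, which adds to the aldehyde of 2 faster than to its carbonate; on warming, alkoxide 18 takes over the Boc group and loses tert-butyl carbonate to give the (E)-ortho-quinone methide 19, which enol ether 15 captures in an inverse-electron-demand oxa-Diels–Alder reaction. The closest known reaction type is the three-component synthesis of 2-alkoxy-4-arylchromans from an O-Boc salicylaldehyde, an aryl Grignard reagent and an enol ether, including enol ethers of trans-2-phenylcyclohexanol as chiral controllers. Ring C is closed by an intermolecular [4+2] cycloaddition in which C3–C4 and O1–C2 form in one asynchronous suprafacial event, the nucleophilic aryl-bearing carbon of 15 bonding to the methide carbon. C4 follows from the endo position of the alkoxy group over the (E)-quinone methide (C2–O and C4–aryl cis), C3 from the (E) geometry of 15 (aryl trans to the alkoxy group, hence 3,4-trans), and the absolute sense of all three new centres from the phenyl-screened face of the auxiliary, the remote C3' taking no part. The step needs capture of 19 by 15 to outrun attack by a second aryl metal or self-condensation, which the donor-stabilised non-enolisable diaryl methide, the magnesium bromide that activates its carbonyl, the excess of 15 and the absence of any free hydroxyl group should secure.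

Step 11
Reactants: 20 (2R,3S,4R)-7-(benzyloxy)-3-[2-(benzyloxy)-4-methoxyphenyl]-4-{4-(benzyloxy)-5-[(2R,3S)-7-(benzyloxy)-2-{[(1S,2R)-2-phenylcyclohexyl]oxy}chroman-3-yl]-2-methoxyphenyl}-2-{[(1S,2R)-2-phenylcyclohexyl]oxy}chromane
Product: 21 (3S,4R)-7-(benzyloxy)-3-[2-(benzyloxy)-4-methoxyphenyl]-4-{4-(benzyloxy)-5-[(3S)-7-(benzyloxy)chroman-3-yl]-2-methoxyphenyl}chromane
Conditions: Et3SiH (8 equiv), Me3SiOTf (20 mol %), CH2Cl2, −78 to −30 °C; Et3N quench
Reagents that add atoms: none
Why: Silyl-triflate-catalysed ionic hydrogenation of both acetals, in which silylation of the more basic exocyclic oxygen expels the auxiliary as its silyl ether and each cyclic oxocarbenium ion takes hydride from Et3SiH at low temperature before it can lose the C3 proton, so that C2 and C2' become methylene while C3, C4, C3' and the benzyl ethers stay untouched.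

Step 12
Reactants: 21 (3S,4R)-7-(benzyloxy)-3-[2-(benzyloxy)-4-methoxyphenyl]-4-{4-(benzyloxy)-5-[(3S)-7-(benzyloxy)chroman-3-yl]-2-methoxyphenyl}chromane
Product: 22 (3S,4R)-4-{4-hydroxy-5-[(3S)-7-hydroxychroman-3-yl]-2-methoxyphenyl}-3-(2-hydroxy-4-methoxyphenyl)chroman-7-ol (CNP0152030.1)
Conditions: H2 (1 atm), 10% Pd/C, EtOAc/MeOH (1:1), rt
Reagents that add atoms: none
Why: Hydrogenolysis of the four aryl benzyl ethers over palladium should free the four phenols, and since the target has no benzylic C–O bond and no other reducible group nothing else should change.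

**Compound list**

1 | 4-(benzyloxy)-2-hydroxybenzaldehyde | O=Cc1ccc(OCc2ccccc2)cc1O | starting material
2 | 5-(benzyloxy)-2-formylphenyl tert-butyl carbonate | O=Cc1ccc(OCc2ccccc2)cc1OC(=O)OC(C)(C)C | intermediate
3 | 5-(benzyloxy)-2-(hydroxymethyl)phenyl tert-butyl carbonate | OCc1ccc(OCc2ccccc2)cc1OC(=O)OC(C)(C)C | intermediate
4 | 5-bromo-2-hydroxy-4-methoxybenzaldehyde | COc1cc(O)c(C=O)cc1Br | starting material
5 | 2-(benzyloxy)-5-bromo-4-methoxybenzaldehyde | COc1cc(OCc2ccccc2)c(C=O)cc1Br | intermediate
6 | 1-(benzyloxy)-4-bromo-2-[(E)-2-iodoethenyl]-5-methoxybenzene | COc1cc(OCc2ccccc2)c(/C=C/I)cc1Br | intermediate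
7 | (1S,2R)-2-phenylcyclohexan-1-ol (trans) | O[C@H]1CCCC[C@@H]1c1ccccc1 | starting material
8 | 1-(benzyloxy)-4-bromo-5-methoxy-2-[(E)-2-{[(1S,2R)-2-phenylcyclohexyl]oxy}ethenyl]benzene | COc1cc(OCc2ccccc2)c(/C=C/O[C@H]2CCCC[C@@H]2c2ccccc2)cc1Br | intermediate
9 | chloromagnesium alkoxide of 3 (not isolated) | CC(C)(C)OC(=O)Oc1cc(OCc2ccccc2)ccc1CO[Mg]Cl | intermediate
10 | 3-(benzyloxy)-6-methylidenecyclohexa-2,4-dien-1-one (ortho-quinone methide, not isolated) | C=C1C=CC(OCc2ccccc2)=CC1=O | intermediate
11 | (2R,3S)-7-(benzyloxy)-3-[2-(benzyloxy)-5-bromo-4-methoxyphenyl]-2-{[(1S,2R)-2-phenylcyclohexyl]oxy}chromane (2,3-trans) | COc1cc(OCc2ccccc2)c([C@H]2[C@H](O[C@H]3CCCC[C@@H]3c3ccccc3)Oc3cc(OCc4ccccc4)ccc3C2)cc1Br | intermediate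
12 | 2-hydroxy-4-methoxybenzaldehyde | COc1ccc(C=O)c(O)c1 | starting material
13 | 2-(benzyloxy)-4-methoxybenzaldehyde | COc1ccc(C=O)c(OCc2ccccc2)c1 | intermediate
14 | 2-(benzyloxy)-1-[(E)-2-iodoethenyl]-4-methoxybenzene | COc1ccc(/C=C/I)c(OCc2ccccc2)c1 | intermediate
15 | 2-(benzyloxy)-4-methoxy-1-[(E)-2-{[(1S,2R)-2-phenylcyclohexyl]oxy}ethenyl]benzene | COc1ccc(/C=C/O[C@H]2CCCC[C@@H]2c2ccccc2)c(OCc2ccccc2)c1 | intermediate
16 | {4-(benzyloxy)-5-[(2R,3S)-7-(benzyloxy)-2-{[(1S,2R)-2-phenylcyclohexyl]oxy}chroman-3-yl]-2-methoxyphenyl}lithium (not isolated) | COc1cc(OCc2ccccc2)c([C@H]2[C@H](O[C@H]3CCCC[C@@H]3c3ccccc3)Oc3cc(OCc4ccccc4)ccc3C2)cc1[Li] | intermediate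
17 | {4-(benzyloxy)-5-[(2R,3S)-7-(benzyloxy)-2-{[(1S,2R)-2-phenylcyclohexyl]oxy}chroman-3-yl]-2-methoxyphenyl}magnesium bromide (not isolated) | COc1cc(OCc2ccccc2)c([C@H]2[C@H](O[C@H]3CCCC[C@@H]3c3ccccc3)Oc3cc(OCc4ccccc4)ccc3C2)cc1[Mg]Br | intermediate
18 | bromomagnesium alkoxide of the diarylmethanol from 17 and 2, both carbinol epimers (not isolated) | COc1cc(OCc2ccccc2)c([C@H]2[C@H](O[C@H]3CCCC[C@@H]3c3ccccc3)Oc3cc(OCc4ccccc4)ccc3C2)cc1C(O[Mg]Br)c1ccc(OCc2ccccc2)cc1OC(=O)OC(C)(C)C | intermediate
19 | (6E)-3-(benzyloxy)-6-({4-(benzyloxy)-5-[(2R,3S)-7-(benzyloxy)-2-{[(1S,2R)-2-phenylcyclohexyl]oxy}chroman-3-yl]-2-methoxyphenyl}methylidene)cyclohexa-2,4-dien-1-one (ortho-quinone methide, not isolated) | O=C1C=C(OCc2ccccc2)C=C/C1=C\c1cc([C@H]2[C@H](O[C@H]3CCCC[C@@H]3c3ccccc3)Oc3cc(OCc4ccccc4)ccc3C2)c(OCc2ccccc2)cc1OC | intermediate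
20 | (2R,3S,4R)-7-(benzyloxy)-3-[2-(benzyloxy)-4-methoxyphenyl]-4-{4-(benzyloxy)-5-[(2R,3S)-7-(benzyloxy)-2-{[(1S,2R)-2-phenylcyclohexyl]oxy}chroman-3-yl]-2-methoxyphenyl}-2-{[(1S,2R)-2-phenylcyclohexyl]oxy}chromane | COc1ccc([C@H]2[C@H](O[C@H]3CCCC[C@@H]3c3ccccc3)Oc3cc(OCc4ccccc4)ccc3[C@@H]2c2cc([C@H]3[C@H](O[C@H]4CCCC[C@@H]4c4ccccc4)Oc4cc(OCc5ccccc5)ccc4C3)c(OCc3ccccc3)cc2OC)c(OCc2ccccc2)c1 | intermediate
21 | (3S,4R)-7-(benzyloxy)-3-[2-(benzyloxy)-4-methoxyphenyl]-4-{4-(benzyloxy)-5-[(3S)-7-(benzyloxy)chroman-3-yl]-2-methoxyphenyl}chromane | COc1ccc([C@H]2COc3cc(OCc4ccccc4)ccc3[C@@H]2c2cc([C@H]3COc4cc(OCc5ccccc5)ccc4C3)c(OCc3ccccc3)cc2OC)c(OCc2ccccc2)c1 | intermediate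
22 | CNP0152030.1, (3S,4R)-4-{4-hydroxy-5-[(3S)-7-hydroxychroman-3-yl]-2-methoxyphenyl}-3-(2-hydroxy-4-methoxyphenyl)chroman-7-ol | COc1ccc([C@H]2COc3cc(O)ccc3[C@@H]2c2cc([C@H]3COc4cc(O)ccc4C3)c(O)cc2OC)c(O)c1 | target

**Step count and risks**

Total steps: 12. Longest linear sequence: 7 (steps 3, 4, 5, 6, 10, 11, 12).

Steps most likely to fail:

Step 10 (key step). Capture of the hindered, donor-stabilised quinone methide by the bulky enol ether may be too slow, so that self-condensation or conjugate addition of a second aryl metal intervenes, or the endo and facial preferences may erode at the temperature needed. The fallback sets out from 11 and returns at 20. Aryllithium 16 would be added at −78 °C to aldehyde 1 that has first been turned into its bromomagnesium phenoxide with MeMgBr (1.0 equiv), giving after NH4Cl work-up the ortho-hydroxybenzhydrol {4-(benzyloxy)-5-[(2R,3S)-7-(benzyloxy)-2-{[(1S,2R)-2-phenylcyclohexyl]oxy}chroman-3-yl]-2-methoxyphenyl}[4-(benzyloxy)-2-hydroxyphenyl]methanol F1 as a mixture of carbinol epimers. F1 would then be dehydrated to 19 under Brønsted-acid catalysis (BINOL-derived chiral phosphoric acid, 5 mol %, enantiomer matched to the auxiliary, 4 Å molecular sieves, toluene, −20 °C) in the presence of 15 (2 equiv). The quinone methide would thus form slowly, be protonated and more electrophilic, and be paired with a chiral anion while it is trapped to give 20.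

Step 6. The unsubstituted quinone methide may show too small a facial preference toward the β-aryl enol ether, giving a mixture of C3' epimers. The fallback sets out from 11 (as the mixture of facial isomers) and returns at 21. Pyridinium p-toluenesulfonate in refluxing toluene would eliminate the auxiliary alcohol 7 to the achiral enol ether 7-(benzyloxy)-3-[2-(benzyloxy)-5-bromo-4-methoxyphenyl]-4H-chromene F2. Asymmetric hydrogenation of this aryl-conjugated cyclic enol ether ([Ir(cod)(tBu-PHOX)]BArF, ligand enantiomer chosen to give (3S), H2 50 bar, CH2Cl2) would set C3' by catalyst control and give (3S)-7-(benzyloxy)-3-[2-(benzyloxy)-5-bromo-4-methoxyphenyl]chromane F3. F3 would be taken through the conditions of step 10 with 2 and 15 to the mono-acetal (2R,3S,4R)-7-(benzyloxy)-3-[2-(benzyloxy)-4-methoxyphenyl]-4-{4-(benzyloxy)-5-[(3S)-7-(benzyloxy)chroman-3-yl]-2-methoxyphenyl}-2-{[(1S,2R)-2-phenylcyclohexyl]oxy}chromane F4, which the conditions of step 11 would reduce to 21.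

Step 11. The acetals may ionise at the endocyclic C2–O1 bond, leading to reductive ring opening, or an oxocarbenium ion may lose its C3 proton before hydride arrives, leading to epimerisation. The fallback sets out from 20 and returns at 21. Mild aqueous acid (AcOH/H2O/THF, rt) would hydrolyse both acetals with recovery of 7 to the bis-lactol (3S,4R)-7-(benzyloxy)-3-[2-(benzyloxy)-4-methoxyphenyl]-4-{4-(benzyloxy)-5-[(3S)-7-(benzyloxy)-2-hydroxychroman-3-yl]-2-methoxyphenyl}chroman-2-ol F5 (anomer mixtures). NaBH4 (EtOH/THF, 0 °C) would reduce the open hydroxy-aldehyde forms to (2S,3R)-2-[2-(benzyloxy)-4-methoxyphenyl]-3-[4-(benzyloxy)-2-hydroxyphenyl]-3-{4-(benzyloxy)-5-[(2S)-1-[4-(benzyloxy)-2-hydroxyphenyl]-3-hydroxypropan-2-yl]-2-methoxyphenyl}propan-1-ol F6. A double Mitsunobu etherification (PPh3, DIAD, THF, 0 °C) would then close rings C and C' through the O1–C2 and O1'–C2' bonds, away from the stereocentres, to give 21.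

Further compounds
F1 | step 10 | {4-(benzyloxy)-5-[(2R,3S)-7-(benzyloxy)-2-{[(1S,2R)-2-phenylcyclohexyl]oxy}chroman-3-yl]-2-methoxyphenyl}[4-(benzyloxy)-2-hydroxyphenyl]methanol (carbinol epimers) | COc1cc(OCc2ccccc2)c([C@H]2[C@H](O[C@H]3CCCC[C@@H]3c3ccccc3)Oc3cc(OCc4ccccc4)ccc3C2)cc1C(O)c1ccc(OCc2ccccc2)cc1O
F2 | step 6 | 7-(benzyloxy)-3-[2-(benzyloxy)-5-bromo-4-methoxyphenyl]-4H-chromene | COc1cc(OCc2ccccc2)c(C2=COc3cc(OCc4ccccc4)ccc3C2)cc1Br
F3 | step 6 | (3S)-7-(benzyloxy)-3-[2-(benzyloxy)-5-bromo-4-methoxyphenyl]chromane | COc1cc(OCc2ccccc2)c([C@H]2COc3cc(OCc4ccccc4)ccc3C2)cc1Br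
F4 | step 6 | (2R,3S,4R)-7-(benzyloxy)-3-[2-(benzyloxy)-4-methoxyphenyl]-4-{4-(benzyloxy)-5-[(3S)-7-(benzyloxy)chroman-3-yl]-2-methoxyphenyl}-2-{[(1S,2R)-2-phenylcyclohexyl]oxy}chromane | COc1ccc([C@H]2[C@H](O[C@H]3CCCC[C@@H]3c3ccccc3)Oc3cc(OCc4ccccc4)ccc3[C@@H]2c2cc([C@H]3COc4cc(OCc5ccccc5)ccc4C3)c(OCc3ccccc3)cc2OC)c(OCc2ccccc2)c1
F5 | step 11 | (3S,4R)-7-(benzyloxy)-3-[2-(benzyloxy)-4-methoxyphenyl]-4-{4-(benzyloxy)-5-[(3S)-7-(benzyloxy)-2-hydroxychroman-3-yl]-2-methoxyphenyl}chroman-2-ol (anomer mixtures) | COc1ccc([C@H]2C(O)Oc3cc(OCc4ccccc4)ccc3[C@@H]2c2cc([C@H]3C(O)Oc4cc(OCc5ccccc5)ccc4C3)c(OCc3ccccc3)cc2OC)c(OCc2ccccc2)c1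
F6 | step 11 | (2S,3R)-2-[2-(benzyloxy)-4-methoxyphenyl]-3-[4-(benzyloxy)-2-hydroxyphenyl]-3-{4-(benzyloxy)-5-[(2S)-1-[4-(benzyloxy)-2-hydroxyphenyl]-3-hydroxypropan-2-yl]-2-methoxyphenyl}propan-1-ol | COc1ccc([C@@H](CO)[C@H](c2ccc(OCc3ccccc3)cc2O)c2cc([C@@H](CO)Cc3ccc(OCc4ccccc4)cc3O)c(OCc3ccccc3)cc2OC)c(OCc2ccccc2)c1
A1 | direct plan | formononetin (7-hydroxy-3-(4-methoxyphenyl)-4H-chromen-4-one) | COc1ccc(cc1)C1=COc2cc(O)ccc2C1=O
A2 | direct plan | (3S,4S)-cis-4-hydroxy-3-(4-methoxyphenyl)chroman-7-yl pivalate | COc1ccc([C@H]2COc3cc(OC(=O)C(C)(C)C)ccc3[C@H]2O)cc1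
A3 | direct plan | (6aS,11aS)-medicarpin 3-O-pivalate | COc1ccc2[C@H]3COc4cc(OC(=O)C(C)(C)C)ccc4[C@H]3Oc2c1
A4 | direct plan | (3S)-vestitol 7-O-pivalate | COc1ccc([C@H]2COc3cc(OC(=O)C(C)(C)C)ccc3C2)c(O)c1
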